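**Plan**
Retrosynthesis: the δ-lactone is cut at C20–O (giving a C7 acid and a C1–C10–C20 siloxycyclopropane), ring D at C13–C16 (aldol), ring C at C8–C14 (radical closure), then C8–C15, C8–C9 (Michael), C9=C10 (aldol condensation) and C5–C6 (conjugate addition), back to 4,4-dimethylcyclohex-2-en-1-one.
Forward: ring A is dressed first (C6, then the C9–C8–C7 arm), the spirolactone is closed, the ring A enone is installed, and rings C and D are built on the lactone.
Enabling feature: C20 is a CH2 on the quaternary C10 next to the C1 ketone, so C1/C10/C20 can be stored as a cyclopropanol silyl ether; opening its strained C1–C20 bond with iodonium frees the ketone and leaves C20 electrophilic, 6-exo to the C7 carboxylate.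
Stereochemistry: C5 by catalyst control; C9 by attack anti to the C5 substituent; C10 by hydroxyl-directed cyclopropanation; C8 by cis-selective closure of ring C; C13 by the bridge; C16 by kinetic protonation.

Key step: step 11

Remark on labels: positions are numbered as in the kaurane skeleton (ring A = C1–C5, C10; lactone = C7, O, C20, C10, C9, C8; ring C = C8, C9, C11–C14; ring D = C8, C14, C13, C16, C15; C6 = CH2OH carbon; C17 = methyl).
Assumption: the copper catalyst of step 3 is taken to give the (3S) product with one ligand enantiomer; the sense of induction is to be established on the first run.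

Step 1
Reactants: 1 2-chloroprop-2-en-1-ol; 2 triethyl orthoacetate
Product: 3 ethyl 4-chloropent-4-enoate
Conditions: EtCO2H (cat.), 140 °C, EtOH distilled off
Reagents that add atoms: none
Why: Johnson–Claisen rearrangement of the mixed ketene acetal places the ester two carbons from the 2-chloroalkene; no stereocenter is formed.

Step 2
Reactants: 3 ethyl 4-chloropent-4-enoate
Product: 4 4-chloropent-4-enal
Conditions: i-Bu2AlH, CH2Cl2, −78 °C; aq Rochelle salt
Reagents that add atoms: none
Why: partial reduction of the ester stops at the aldehyde because the tetrahedral aluminate is stable at low temperature, and the vinyl chloride is inert.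

Step 3
Reactants: 5 4,4-dimethylcyclohex-2-en-1-one; 6 (chloromethyl)dimethyl(propan-2-yloxy)silane; 4 4-chloropent-4-enal
Product: 9 (2R,3S)-2-(4-chloro-1-hydroxypent-4-en-1-yl)-3-{[dimethyl(propan-2-yloxy)silyl]methyl}-4,4-dimethylcyclohexan-1-one (both carbinol epimers), via Grignard reagent 7 (not isolated), via magnesium enolate 8 (not isolated)
Conditions: 6, Mg, THF; CuBr·SMe2 (5 mol %), 1-[2-(diphenylphosphino)ferrocenyl]ethyldicyclohexylphosphine (6 mol %, the Josiphos enantiomer that delivers the (3S) product), 5, t-BuOMe, −78 °C; then 4, −78 °C; aq NH4Cl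
Reagents that add atoms: none
Why: copper-catalysed asymmetric conjugate addition of the hydroxymethyl-equivalent Grignard reagent sets C5 by ligand control, and the regiodefined magnesium enolate is trapped by aldol addition to 4 trans to the new substituent (the C10 and carbinol centres are erased in step 5).

Step 4
Reactants: 9 silyl aldol
Product: 10 (2R,3S)-2-(4-chloro-1-hydroxypent-4-en-1-yl)-3-(hydroxymethyl)-4,4-dimethylcyclohexan-1-one (both carbinol epimers)
Conditions: 30% H2O2, KF, KHCO3, THF/MeOH, rt
Reagents that add atoms: hydrogen peroxide, OO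
Why: Tamao oxidation moves C6 from silicon to oxygen with retention and unveils the primary alcohol without touching C5.

Step 5
Reactants: 10 diol
Product: 12 [(1R,2E)-2-(4-chloropent-4-en-1-ylidene)-6,6-dimethyl-3-oxocyclohexyl]methyl acetate, via diacetate 11 (not isolated)
Conditions: Ac2O, pyridine, DMAP (cat.), CH2Cl2, 0 °C to rt; then DBU, rt
Reagents that add atoms: acetic anhydride, CC(=O)OC(C)=O
Why: acetylation followed by E1cB elimination of the β-acetoxy ketone should give the (E)-alkylidene ketone (chain anti to C=O), while the primary acetate blocks oxa-Michael addition of C6–OH.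

Step 6
Reactants: 12 alkylidene ketone; 13 tert-butyl[(1-methoxyethenyl)oxy]dimethylsilane
Product: 14 methyl (3R)-3-[(6R)-6-(acetoxymethyl)-2-{[tert-butyl(dimethyl)silyl]oxy}-5,5-dimethylcyclohex-1-en-1-yl]-6-chlorohept-6-enoate
Conditions: TBSOTf (10 mol %), CH2Cl2, −78 °C
Reagents that add atoms: none
Why: Mukaiyama–Michael addition with silyl transfer; the ketene silyl acetal should attack C9 of the s-cis enone anti to the C5–CH2OAc group, which A(1,3) strain with the (E)-chain holds pseudoaxial, setting C9 and returning the C1=C10 silyl enol ether regiospecifically.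

Step 7
Reactants: 14 acetate
Product: 15 methyl (3R)-3-[(6R)-2-{[tert-butyl(dimethyl)silyl]oxy}-6-(hydroxymethyl)-5,5-dimethylcyclohex-1-en-1-yl]-6-chlorohept-6-enoate
Conditions: K2CO3 (0.2 equiv), MeOH, 0 °C
Reagents that add atoms: none
Why: mild Zemplén-type methanolysis removes the primary acetate, while the hindered tetrasubstituted silyl enol ether and the methyl ester should persist.

Step 8
Reactants: 15 homoallylic alcohol
Product: 16 methyl (3R)-3-[6-{[tert-butyl(dimethyl)silyl]oxy}-2-(hydroxymethyl)-3,3-dimethylbicyclo[4.1.0]heptan-1-yl]-6-chlorohept-6-enoate (cyclopropane CH2 = C20 cis to CH2OH)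
Conditions: Et2Zn, CH2I2, CH2Cl2, 0 °C
Reagents that add atoms: diiodomethane, ICI
Why: hydroxyl-directed Simmons–Smith cyclopropanation; the zinc alkoxide of C6–OH delivers CH2 to the electron-rich enol ether on its own face (also the face anti to the axial C4 methyl), fixing C10 with C20 cis to C6 and the cis-fused C1.

Step 9
Reactants: 16 cyclopropane alcohol
Product: 17 the C6 tert-butyldiphenylsilyl ether of 16
Conditions: TBDPSCl, imidazole, DMF, rt
Reagents that add atoms: tert-butyl(chloro)diphenylsilane, CC(C)(C)[Si](Cl)(c1ccccc1)c1ccccc1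
Why: standard silylation of the primary alcohol, so that later electrophilic and basic steps meet no free C6–OH.

Step 10
Reactants: 17 methyl ester
Product: 18 (3R)-6-chlorohept-6-enoic acid carrying at C3 the siloxycyclopropane ring A unit of 17
Conditions: LiOH, THF/MeOH/H2O, rt; AcOH to pH 5
Reagents that add atoms: lithium hydroxide, [Li+].[OH-]
Why: saponification of the unhindered methyl ester; both silyl ethers and the cyclopropane are stable to aqueous base and to the buffered work-up.

Step 11
Reactants: 18 siloxycyclopropane acid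
Product: 20 5-(3-chlorobut-3-en-1-yl)-11-({[tert-butyl(diphenyl)silyl]oxy}methyl)-10,10-dimethyl-2-oxaspiro[5.5]undecane-3,7-dione (C9, C10 and C5 as in 28), via iodo keto acid 19 (not isolated)
Conditions: NIS, MeCN, 0 °C, dark; then Cs2CO3, 50 °C
Reagents that add atoms: none
Why: Iodonium from NIS attacks the least substituted corner of the oxygen-activated cyclopropane (C20), the C1–C20 bond opens with release of ring strain, and loss of the silyl group reveals the C1 ketone with C20 as a primary iodide; the caesium carboxylate of C7 then forms the C20–O bond and closes the δ-lactone. The closest known reaction types are N-halosuccinimide ring opening of siloxycyclopropanes to β-halo ketones and lactonisation by carboxylate O-alkylation. The ring closes in the 6-exo-tet mode. No stereocenter is created: C10 keeps the configuration set in step 8 because none of its bonds is broken. The step needs cleavage of the external C1–C20 bond and not the internal C1–C10 bond, which the polar two-electron pathway at the unhindered CH2 secures (a radical pathway would favour ring expansion), and it needs O-alkylation only, which the silyl cap on C6–OH and the quaternary C10 (no elimination possible) secure.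

Step 12
Reactants: 20 spiro keto lactone
Product: 21 the undec-8-ene-3,7-dione corresponding to 20 (ring A C2=C3 enone)
Conditions: IBX, DMSO/toluene, 75 °C
Reagents that add atoms: none
Why: IBX dehydrogenation through the ketone enol; only C2–C3 can desaturate because C10 is quaternary, and the lactone does not react.

Step 13
Reactants: 21 enone lactone; 22 N-methoxy-N-methylpropanamide
Product: 23 the C8-propanoyl lactone of 21 (C8 epimers)
Conditions: LiN(SiMe3)2 (2.2 equiv), THF, −78 °C; then 22; aq NH4Cl
Reagents that add atoms: none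
Why: Claisen-type C-acylation of the lactone enolate with a Weinreb amide (the chelated adduct prevents over-addition); the ring A enone has no α- or γ-hydrogen, so only C8 is deprotonated.

Step 14
Reactants: 23 β-keto lactone
Product: 24 cis-fused lactone/cyclohexanone (C13 ketone) bearing the C8 propanoyl group, spiro to the ring A enone
Conditions: Mn(OAc)3·2H2O (2.2 equiv), Cu(OAc)2·H2O (20 mol %), AcOH, 50 °C; H2O
Reagents that add atoms: water, O
Why: oxidative free-radical cyclisation in which the enolate on trivalent manganese gives the C8 radical, which adds 6-endo to the CH2 end of the 2-chloroalkene, and oxidation and hydrolysis of the α-chloro radical give the C13 ketone; the C9 chain sits pseudoaxial (A(1,2) strain with the C8 acyl group) and attacks on its own face, so C8 is set with C14 syn to C11.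

Step 15
Reactants: 24 diketone
Product: 27 the C6 tert-butyldiphenylsilyl ether of 28, via lithium aldolate 25 (not isolated), via enolate dianion 26 (not isolated)
Conditions: LiN(SiMe3)2 (1.0 equiv), THF, −78 to 0 °C; then LiN(i-Pr)2 (1.6 equiv), −78 to −40 °C; then AcOH, −78 °C
Reagents that add atoms: none
Why: intramolecular aldol addition of the propanoyl enolate (C16) to the C13 ketone closes ring D as a bicyclo[3.2.1]octane (C13 fixed by the bridge from C8), and kinetic protonation of the regenerated C15–C16 enolate from the open exo face (the side of the C14 bridge) should place the C16 methyl endo as required.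

Step 16
Reactants: 27 silyl ether
Product: 28 CNP0533761.1
Conditions: HF·pyridine, pyridine/THF, 0 °C to rt
Reagents that add atoms: none
Why: fluoride desilylation under weakly acidic conditions, which should avoid retro-aldol opening and C16 epimerisation.

**Compound list**
1 | 2-chloroprop-2-en-1-ol | OCC(Cl)=C | starting material
2 | triethyl orthoacetate | CCOC(C)(OCC)OCC | starting material
3 | ethyl 4-chloropent-4-enoate | CCOC(=O)CCC(Cl)=C | intermediate
4 | 4-chloropent-4-enal | O=CCCC(Cl)=C | intermediate
5 | 4,4-dimethylcyclohex-2-en-1-one | CC1(C)CCC(=O)C=C1 | starting material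
6 | (chloromethyl)dimethyl(propan-2-yloxy)silane | CC(C)O[Si](C)(C)CCl | starting material
7 | {[dimethyl(propan-2-yloxy)silyl]methyl}magnesium chloride | CC(C)O[Si](C)(C)C[Mg]Cl | intermediate
8 | chloromagnesium (3S)-3-{[dimethyl(propan-2-yloxy)silyl]methyl}-4,4-dimethylcyclohex-1-en-1-olate | Cl[Mg]OC1=C[C@H](C[Si](C)(C)OC(C)C)C(C)(C)CC1 | intermediate
9 | (2R,3S)-2-(4-chloro-1-hydroxypent-4-en-1-yl)-3-{[dimethyl(propan-2-yloxy)silyl]methyl}-4,4-dimethylcyclohexan-1-one (carbinol epimers) | O=C1CCC(C)(C)[C@@H](C[Si](C)(C)OC(C)C)[C@@H]1C(O)CCC(Cl)=C | intermediate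
10 | (2R,3S)-2-(4-chloro-1-hydroxypent-4-en-1-yl)-3-(hydroxymethyl)-4,4-dimethylcyclohexan-1-one (carbinol epimers) | O=C1CCC(C)(C)[C@@H](CO)[C@@H]1C(O)CCC(Cl)=C | intermediate
11 | diacetate of 10 | O=C1CCC(C)(C)[C@@H](COC(C)=O)[C@@H]1C(OC(C)=O)CCC(Cl)=C | intermediate
12 | [(1R,2E)-2-(4-chloropent-4-en-1-ylidene)-6,6-dimethyl-3-oxocyclohexyl]methyl acetate | CC(=O)OC[C@@H]1C(C)(C)CCC(=O)/C1=C/CCC(Cl)=C | intermediate
13 | tert-butyl[(1-methoxyethenyl)oxy]dimethylsilane | COC(=C)O[Si](C)(C)C(C)(C)C | starting material
14 | methyl (3R)-3-[(6R)-6-(acetoxymethyl)-2-{[tert-butyl(dimethyl)silyl]oxy}-5,5-dimethylcyclohex-1-en-1-yl]-6-chlorohept-6-enoate | COC(=O)C[C@@H](CCC(Cl)=C)C1=C(O[Si](C)(C)C(C)(C)C)CCC(C)(C)[C@H]1COC(C)=O | intermediate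
15 | methyl (3R)-3-[(6R)-2-{[tert-butyl(dimethyl)silyl]oxy}-6-(hydroxymethyl)-5,5-dimethylcyclohex-1-en-1-yl]-6-chlorohept-6-enoate | COC(=O)C[C@@H](CCC(Cl)=C)C1=C(O[Si](C)(C)C(C)(C)C)CCC(C)(C)[C@H]1CO | intermediate
16 | methyl (3R)-3-[6-{[tert-butyl(dimethyl)silyl]oxy}-2-(hydroxymethyl)-3,3-dimethylbicyclo[4.1.0]heptan-1-yl]-6-chlorohept-6-enoate (cyclopropane CH2 cis to CH2OH) | COC(=O)C[C@@H](CCC(Cl)=C)[C@]12C[C@@]1(O[Si](C)(C)C(C)(C)C)CCC(C)(C)[C@H]2CO | intermediate
17 | C6 tert-butyldiphenylsilyl ether of 16 | COC(=O)C[C@@H](CCC(Cl)=C)[C@]12C[C@@]1(O[Si](C)(C)C(C)(C)C)CCC(C)(C)[C@H]2CO[Si](c1ccccc1)(c1ccccc1)C(C)(C)C | intermediate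
18 | carboxylic acid from 17 | OC(=O)C[C@@H](CCC(Cl)=C)[C@]12C[C@@]1(O[Si](C)(C)C(C)(C)C)CCC(C)(C)[C@H]2CO[Si](c1ccccc1)(c1ccccc1)C(C)(C)C | intermediate
19 | (3R)-6-chloro-3-[2-({[tert-butyl(diphenyl)silyl]oxy}methyl)-1-(iodomethyl)-3,3-dimethyl-6-oxocyclohexyl]hept-6-enoic acid (CH2I cis to CH2OSi) | OC(=O)C[C@@H](CCC(Cl)=C)[C@]1(CI)C(=O)CCC(C)(C)[C@H]1CO[Si](c1ccccc1)(c1ccccc1)C(C)(C)C | intermediate
20 | 5-(3-chlorobut-3-en-1-yl)-11-({[tert-butyl(diphenyl)silyl]oxy}methyl)-10,10-dimethyl-2-oxaspiro[5.5]undecane-3,7-dione (lactone CH2O cis to CH2OSi; C9 as in 14) | O=C1C[C@@H](CCC(Cl)=C)[C@]2(CO1)C(=O)CCC(C)(C)[C@H]2CO[Si](c1ccccc1)(c1ccccc1)C(C)(C)C | intermediate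
21 | 5-(3-chlorobut-3-en-1-yl)-11-({[tert-butyl(diphenyl)silyl]oxy}methyl)-10,10-dimethyl-2-oxaspiro[5.5]undec-8-ene-3,7-dione | O=C1C[C@@H](CCC(Cl)=C)[C@]2(CO1)C(=O)C=CC(C)(C)[C@H]2CO[Si](c1ccccc1)(c1ccccc1)C(C)(C)C | intermediate
22 | N-methoxy-N-methylpropanamide | CCC(=O)N(C)OC | starting material
23 | 4-propanoyl derivative of 21 (C8 epimers) | CCC(=O)C1[C@@H](CCC(Cl)=C)[C@]2(COC1=O)C(=O)C=CC(C)(C)[C@H]2CO[Si](c1ccccc1)(c1ccccc1)C(C)(C)C | intermediate
24 | tricyclic diketone: lactone cis-fused to the ring C cyclohexanone (C13 ketone; C8 propanoyl trans to C11) and spiro to the ring A enone | CCC(=O)[C@]12CC(=O)CC[C@H]1[C@]1(COC2=O)C(=O)C=CC(C)(C)[C@H]1CO[Si](c1ccccc1)(c1ccccc1)C(C)(C)C | intermediate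
25 | lithium C13 aldolate of silyl-protected 28 (C16 not defined) | CC1C(=O)[C@]23C[C@@]1([O-])CC[C@H]2[C@]1(COC3=O)C(=O)C=CC(C)(C)[C@H]1CO[Si](c1ccccc1)(c1ccccc1)C(C)(C)C.[Li+] | intermediate
26 | dilithium C13 alkoxide C15–C16 enolate | CC1=C([O-])[C@]23C[C@@]1([O-])CC[C@H]2[C@]1(COC3=O)C(=O)C=CC(C)(C)[C@H]1CO[Si](c1ccccc1)(c1ccccc1)C(C)(C)C.[Li+].[Li+] | intermediate
27 | C6 tert-butyldiphenylsilyl ether of 28 | C[C@H]1C(=O)[C@]23C[C@@]1(O)CC[C@H]2[C@]1(COC3=O)C(=O)C=CC(C)(C)[C@H]1CO[Si](c1ccccc1)(c1ccccc1)C(C)(C)C | intermediate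
28 | CNP0533761.1 (6,13-dihydroxy-16-methyl-1,15-dioxo-6,7-seco-kaur-2-en-7,20-olide; C16 methyl endo) | C[C@H]1C(=O)[C@]23C[C@@]1(O)CC[C@H]2[C@]1(COC3=O)C(=O)C=CC(C)(C)[C@H]1CO | target

**Count and risks**
Total step count: 16. Longest linear sequence: 16 steps (1 to 28); the branch from 5 is 14 steps.

Steps most likely to fail:

Step 3. The bulky silylmethyl Grignard reagent may add slowly or with poor face discrimination next to the quaternary C4, and 1,2-addition may compete. The fallback sets out from 5 and comes back at 9. Reagent 7 is added to 5 with CuI and Me3SiCl without a chiral ligand to give the racemic trimethylsilyl enol ether F1. Saegusa–Ito oxidation with Pd(OAc)2 erases the stereocenter and gives the 3-substituted enone F2. Asymmetric 1,4-reduction with a copper hydride catalyst made from Cu(OAc)2·H2O, (R)-DTBM-SEGPHOS and Ph2SiH2 then sets C5 by hydride delivery to the β,β-disubstituted enone and gives the regiodefined diphenylsilyl enol ether F3. MeLi followed by aldehyde 4 gives 9.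

Step 11. Displacement at the neopentyl-type C20 may be too slow, so that the iodide decomposes or rearranges before the ring closes. The fallback sets out from 17 and comes back at 20. NIS opens the cyclopropane of 17 to the iodo keto ester F4, which is isolated. Radical hydroxylation with Bu3SnH under air, then PPh3, converts the iodide into the hydroxy keto ester F5. PPTS in warm toluene closes the δ-lactone by transesterification, so ring closure proceeds by acyl substitution instead of O-alkylation.

Step 15. Retro-aldol opening at the dianion stage, competing aldol closure of the C12 enolate onto C1, or unselective protonation may spoil ring D or C16. The fallback sets out from 24 and comes back at 27. Cyclisation with LiN(SiMe3)2 alone gives the aldol, isolated as the 16-epimeric ketol F6. Its dianion (LiN(i-Pr)2) is selenenylated with PhSeBr to the 16-phenylselanyl ketone F7. H2O2 gives the 16-methylene ketone F8 by selenoxide syn-elimination, since only the methyl group carries β-hydrogens. Hydrogenation with RhCl(PPh3)3 and H2 from the exo face should give 27, replacing protonation by hydrogen delivery to set C16.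

Further compounds
F1 | step 3 | racemic {[dimethyl(propan-2-yloxy)silyl]methyl}-substituted trimethylsilyl enol ether of 4,4-dimethylcyclohexanone | C[Si](C)(C)OC1=CC(C[Si](C)(C)OC(C)C)C(C)(C)CC1
F2 | step 3 | 3-{[dimethyl(propan-2-yloxy)silyl]methyl}-4,4-dimethylcyclohex-2-en-1-one | O=C1C=C(C[Si](C)(C)OC(C)C)C(C)(C)CC1
F3 | step 3 | (3S)-3-{[dimethyl(propan-2-yloxy)silyl]methyl}-4,4-dimethylcyclohex-1-en-1-yl diphenylsilyl ether | c1ccccc1[SiH](c1ccccc1)OC1=C[C@H](C[Si](C)(C)OC(C)C)C(C)(C)CC1
F4 | step 11 | methyl ester of iodo keto acid 19 | COC(=O)C[C@@H](CCC(Cl)=C)[C@]1(CI)C(=O)CCC(C)(C)[C@H]1CO[Si](c1ccccc1)(c1ccccc1)C(C)(C)C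
F5 | step 11 | C20 hydroxy keto methyl ester | COC(=O)C[C@@H](CCC(Cl)=C)[C@]1(CO)C(=O)CCC(C)(C)[C@H]1CO[Si](c1ccccc1)(c1ccccc1)C(C)(C)C
F6 | step 15 | 16-epimer of 27 (C16 methyl exo) | C[C@@H]1C(=O)[C@]23C[C@@]1(O)CC[C@H]2[C@]1(COC3=O)C(=O)C=CC(C)(C)[C@H]1CO[Si](c1ccccc1)(c1ccccc1)C(C)(C)C
F7 | step 15 | 16-phenylselanyl derivative of F6 (C16 not defined) | CC1([Se]c2ccccc2)C(=O)[C@]23C[C@@]1(O)CC[C@H]2[C@]1(COC3=O)C(=O)C=CC(C)(C)[C@H]1CO[Si](c1ccccc1)(c1ccccc1)C(C)(C)C
F8 | step 15 | 16-methylene-15-ketone (C6 silyl ether) | C=C1C(=O)[C@]23C[C@@]1(O)CC[C@H]2[C@]1(COC3=O)C(=O)C=CC(C)(C)[C@H]1CO[Si](c1ccccc1)(c1ccccc1)C(C)(C)C
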